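**Retrosynthetic overview**

1. The target is a 6,12-germacranolide: a ten-membered carbocycle C1–C10 with cis ring alkenes C4=C5 and C1=C10, trans-fused at C6/C7 to an α-methylene-γ-lactone (O on C6, C12=O, C11=C13). The strategy rests on C7 being the γ-carbon of the C13–C11=C7 allyl unit of a 3-(bromomethyl)butenolide that sits next to the C8 carbinol.
2. Last C–C bond: C7–C8, by allyl transfer from a C13 allylchromium to a tethered C8 aldehyde. This closes the carbocycle, sets C7 and C8 and unveils the C11=C13 methylene; angeloylation of C8–OH and desilylation follow.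
3. Butenolide ring (O–C6–C7=C11–C12): carbonylative lactonisation of a C11 iodide obtained by hydroalumination–iodination of a C6 propargylic alcohol; C6 comes from asymmetric reduction of a cis-enynone.
4. cis C4=C5: locked in a temporary six-membered lactone (acrylate ring-closing metathesis on the C2 methallyl carbinol), then opened to a Weinreb amide; C2 from asymmetric methallylboration.
5. C1=C10 with C14 and C9–C8: from but-2-yne-1,4-diol by hydroalumination–iodination and Negishi coupling with a Reformatsky reagent. Ring order: temporary lactone, butenolide, carbocycle.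

Key step: step 20

Remark: carbons carry germacranolide numbers (ring C1–C10, lactone C11–C13 with O on C6, C14 on C10, C15 on C4); TBS = tert-butyldimethylsilyl, TES = triethylsilyl, PMB = 4-methoxybenzyl; a 5-formylbutenolide would enolise at C6, so C6 is created late by ketone reduction and the butenolide is closed after the cis C4=C5 alkene is in place.

**Route**

Step 1
Reactants: 1 but-2-yne-1,4-diol
Product: 2 4-[(tert-butyldimethylsilyl)oxy]but-2-yn-1-ol
Conditions: NaH (1.0 equiv), THF, 0 °C → rt; TBSCl (1.0 equiv)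
Reagents that add atoms: tert-butyldimethylsilyl chloride, CC(C)(C)[Si](C)(C)Cl
Why: O-Silylation of the mono-sodium alkoxide of a symmetrical diol should stop at the mono-TBS ether, which becomes the protected C14 oxygen.

Step 2
Reactants: 2 mono-TBS butynediol
Product: 4 (2Z)-4-[(tert-butyldimethylsilyl)oxy]-3-iodobut-2-en-1-ol, via cyclic alkenylalanate 3 (not isolated)
Conditions: NaAlH2(OCH2CH2OMe)2 (Red-Al), THF, 0 °C; EtOAc; then I2, THF, −78 °C
Reagents that add atoms: iodine, II
Why: Hydroxyl-directed trans-hydroalumination of the propargylic alcohol puts hydride on C1 and aluminium on C10 in a five-membered alkoxyaluminate, and iodinolysis with retention should give the iodide with I cis to C2.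

Step 3
Reactants: 4 (Z)-iodoallylic alcohol; 5 tert-butyl bromoacetate
Product: 7 tert-butyl (3E)-3-{[(tert-butyldimethylsilyl)oxy]methyl}-5-hydroxypent-3-enoate, via zinc ester enolate 6 (not isolated)
Conditions: Zn dust (Me3SiCl-activated), THF, 40 °C; then 4, Pd(PPh3)4 (5 mol %), THF, 50 °C
Reagents that add atoms: none
Why: Negishi coupling of the Reformatsky reagent with the alkenyl iodide goes with retention at C10, so C9 should end up cis to C2 as the ring requires.

Step 4
Reactants: 7 hydroxy ester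
Product: 8 tert-butyl (3E)-3-{[(tert-butyldimethylsilyl)oxy]methyl}-5-oxopent-3-enoate
Conditions: MnO2 (excess), CH2Cl2, rt
Reagents that add atoms: none
Why: MnO2 oxidises only the allylic primary alcohol (allylic oxidation) under neutral conditions, which should leave the alkene geometry and the ester untouched.

Step 5
Reactants: 8 enal
Product: 10 tert-butyl (3E,5S)-3-{[(tert-butyldimethylsilyl)oxy]methyl}-5-hydroxy-7-methylocta-3,7-dienoate, via diisopinocampheylborinate 9 (not isolated)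
Conditions: (−)-Ipc2BOMe, CH2=C(CH3)CH2MgCl, Et2O, −78 °C → rt; then 8, −78 °C; NaBO3·4H2O, THF/H2O, rt
Reagents that add atoms: methallylmagnesium chloride, CC(=C)C[Mg]Cl
Why: Asymmetric methallylboration through a chair Zimmerman–Traxler transition state should add C3 to the Si face of the enal under control of the isopinocampheyl groups derived from (+)-α-pinene, setting C2 as S.

Step 6
Reactants: 10 homoallylic alcohol
Product: 11 (3E,5S)-3-{[(tert-butyldimethylsilyl)oxy]methyl}-7-methylocta-3,7-diene-1,5-diol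
Conditions: LiAlH4, THF, 0 °C
Reagents that add atoms: none
Why: Hydride reduction of the tert-butyl ester brings C8 to the alcohol level before any lactone is present, and any δ-lactone formed from 10 would be reduced to the same diol.

Step 7
Reactants: 11 diol
Product: 12 (4S,5E)-6-{[(tert-butyldimethylsilyl)oxy]methyl}-2-methyl-8-[(triethylsilyl)oxy]octa-1,5-dien-4-ol
Conditions: TESCl (1.05 equiv), imidazole, CH2Cl2, −78 °C
Reagents that add atoms: chlorotriethylsilane, CC[Si](CC)(CC)Cl
Why: Selective O-silylation of the less hindered primary C8 hydroxyl at low temperature should leave the secondary allylic C2 hydroxyl free.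

Step 8
Reactants: 12 mono-TES diol
Product: 13 (4S,5E)-6-{[(tert-butyldimethylsilyl)oxy]methyl}-2-methyl-8-[(triethylsilyl)oxy]octa-1,5-dien-4-yl prop-2-enoate
Conditions: acryloyl chloride, i-Pr2NEt, CH2Cl2, −78 → 0 °C
Reagents that add atoms: acryloyl chloride, C=CC(=O)Cl
Why: O-Acylation puts C6 and C5 on the C2 oxygen as the tether for ring-closing metathesis.

Step 9
Reactants: 13 acrylate
Product: 14 (6S)-6-[(1E)-2-{[(tert-butyldimethylsilyl)oxy]methyl}-4-[(triethylsilyl)oxy]but-1-en-1-yl]-4-methyl-5,6-dihydro-2H-pyran-2-one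
Conditions: second-generation Grubbs catalyst (5 mol %), CH2Cl2 (0.005 M), 40 °C
Reagents that add atoms: none
Why: Ring-closing metathesis of the acrylate with the 1,1-disubstituted alkene gives a six-membered unsaturated lactone, in which the trisubstituted C4=C5 alkene can only have C3 and C6 cis.

Step 10
Reactants: 14 unsaturated δ-lactone
Product: 15 (2Z,5S,6E)-7-{[(tert-butyldimethylsilyl)oxy]methyl}-5-hydroxy-N-methoxy-N,3-dimethyl-9-[(triethylsilyl)oxy]nona-2,6-dienamide
Conditions: MeNH(OMe)·HCl, Me3Al, CH2Cl2, 0 °C → rt; used at once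
Reagents that add atoms: N,O-dimethylhydroxylamine hydrochloride, CNOC.Cl
Why: Weinreb aminolysis with the aluminium amide opens the lactone by acyl substitution, so the cis alkene geometry is carried into the open chain.

Step 11
Reactants: 15 hydroxy Weinreb amide
Product: 16 (2Z,5S,6E)-5-[(tert-butyldimethylsilyl)oxy]-7-{[(tert-butyldimethylsilyl)oxy]methyl}-N-methoxy-N,3-dimethyl-9-[(triethylsilyl)oxy]nona-2,6-dienamide
Conditions: TBSOTf, 2,6-lutidine, CH2Cl2, −78 °C
Reagents that add atoms: tert-butyldimethylsilyl trifluoromethanesulfonate, CC(C)(C)[Si](C)(C)OS(=O)(=O)C(F)(F)F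
Why: Fast O-silylation of the freed C2 hydroxyl blocks relactonisation and installs the C2 protecting group kept to the end.

Step 12
Reactants: 16 Weinreb amide; 17 1-methoxy-4-[(prop-2-yn-1-yloxy)methyl]benzene
Product: 19 (5Z,8S,9E)-8-[(tert-butyldimethylsilyl)oxy]-10-{[(tert-butyldimethylsilyl)oxy]methyl}-1-[(4-methoxybenzyl)oxy]-6-methyl-12-[(triethylsilyl)oxy]dodeca-5,9-dien-2-yn-4-one, via lithium acetylide 18 (not isolated)
Conditions: 17, n-BuLi, THF, −78 °C; then 16, −78 → −20 °C; aq. NH4Cl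
Reagents that add atoms: none
Why: Weinreb ketone synthesis: the acetylide adds once because the chelated tetrahedral intermediate collapses only on work-up, giving the ynone that carries C7, C11 and C13.

Step 13
Reactants: 19 cis-enynone
Product: 20 (4R,5Z,8S,9E)-8-[(tert-butyldimethylsilyl)oxy]-10-{[(tert-butyldimethylsilyl)oxy]methyl}-1-[(4-methoxybenzyl)oxy]-6-methyl-12-[(triethylsilyl)oxy]dodeca-5,9-dien-2-yn-4-ol
Conditions: (R)-2-methyl-CBS-oxazaborolidine (20 mol %), catecholborane, CH2Cl2, −78 °C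
Reagents that add atoms: none
Why: Corey–Bakshi–Shibata reduction, with the linear alkynyl group as the small and the cis-alkenyl group as the large substituent, should deliver hydride to the face that gives the (R)-carbinol at C6.

Step 14
Reactants: 20 C6 propargylic alcohol
Product: 22 (2Z,4R,5Z,8S,9E)-8-[(tert-butyldimethylsilyl)oxy]-10-{[(tert-butyldimethylsilyl)oxy]methyl}-2-iodo-1-[(4-methoxybenzyl)oxy]-6-methyl-12-[(triethylsilyl)oxy]dodeca-2,5,9-trien-4-ol, via cyclic alkenylalanate 21 (not isolated)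
Conditions: NaAlH2(OCH2CH2OMe)2 (Red-Al), THF, 0 °C → rt; EtOAc; then I2, THF, −78 °C
Reagents that add atoms: iodine, II
Why: Hydroxyl-directed trans-hydroalumination puts hydride on C7 and aluminium on C11, and iodinolysis with retention should give the C11 iodide cis to C6.

Step 15
Reactants: 22 (Z)-iodoallylic alcohol
Product: 23 (5R)-5-[(1Z,4S,5E)-4-[(tert-butyldimethylsilyl)oxy]-6-{[(tert-butyldimethylsilyl)oxy]methyl}-2-methyl-8-[(triethylsilyl)oxy]octa-1,5-dien-1-yl]-3-{[(4-methoxybenzyl)oxy]methyl}furan-2(5H)-one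
Conditions: PdCl2(PPh3)2 (5 mol %), CO (1 atm), K2CO3, THF, rt
Reagents that add atoms: carbon monoxide, [C-]#[O+]
Why: Carbonylative lactonisation: oxidative addition of zerovalent palladium into C11–I, CO insertion and capture of the acylpalladium by the cis C6 hydroxyl should close the butenolide with C12 as carbonyl.

Step 16
Reactants: 23 PMB-protected butenolide
Product: 24 (5R)-5-[(1Z,4S,5E)-4-[(tert-butyldimethylsilyl)oxy]-6-{[(tert-butyldimethylsilyl)oxy]methyl}-2-methyl-8-[(triethylsilyl)oxy]octa-1,5-dien-1-yl]-3-(hydroxymethyl)furan-2(5H)-one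
Conditions: DDQ, CH2Cl2/pH 7 buffer, 0 °C
Reagents that add atoms: none
Why: Oxidative cleavage of the electron-rich 4-methoxybenzyl ether frees the C13 hydroxyl while the silyl ethers and the lactone should survive the buffered medium.

Step 17
Reactants: 24 hydroxymethylbutenolide
Product: 25 (5R)-3-(bromomethyl)-5-[(1Z,4S,5E)-4-[(tert-butyldimethylsilyl)oxy]-6-{[(tert-butyldimethylsilyl)oxy]methyl}-2-methyl-8-[(triethylsilyl)oxy]octa-1,5-dien-1-yl]furan-2(5H)-one
Conditions: CBr4, PPh3, CH2Cl2, 0 °C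
Reagents that add atoms: carbon tetrabromide, BrC(Br)(Br)Br
Why: Appel bromination turns the primary allylic alcohol into the bromide under neutral conditions that spare the base-sensitive C6–H of the butenolide.

Step 18
Reactants: 25 bromomethylbutenolide TES ether
Product: 26 (5R)-3-(bromomethyl)-5-[(1Z,4S,5E)-4-[(tert-butyldimethylsilyl)oxy]-6-{[(tert-butyldimethylsilyl)oxy]methyl}-8-hydroxy-2-methylocta-1,5-dien-1-yl]furan-2(5H)-one
Conditions: camphorsulfonic acid (10 mol %), MeOH/CH2Cl2 (1:3), −20 °C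
Reagents that add atoms: none
Why: Acid-catalysed methanolysis removes the primary TES ether far faster than the TBS ethers (selective desilylation), and the allylic bromide should not react with cold methanol in the absence of base.

Step 19
Reactants: 26 bromomethylbutenolide alcohol
Product: 27 (5R)-3-(bromomethyl)-5-[(1Z,4S,5E)-4-[(tert-butyldimethylsilyl)oxy]-6-{[(tert-butyldimethylsilyl)oxy]methyl}-2-methyl-8-oxoocta-1,5-dien-1-yl]furan-2(5H)-one
Conditions: Dess–Martin periodinane, NaHCO3, CH2Cl2, 0 °C; used at once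
Reagents that add atoms: none
Why: Dess–Martin oxidation under buffered, amine-free conditions should give the β,γ-unsaturated C8 aldehyde without moving the C1=C10 alkene into conjugation.

Step 20
Reactants: 27 bromomethylbutenolide aldehyde
Product: 29 (3aR,4S,6E,8S,10Z,11aR)-8-[(tert-butyldimethylsilyl)oxy]-6-{[(tert-butyldimethylsilyl)oxy]methyl}-4-hydroxy-10-methyl-3-methylidene-3a,4,5,8,9,11a-hexahydrocyclodeca[b]furan-2(3H)-one, via allylchromium dichloride 28 (not isolated)
Conditions: CrCl2 (10 equiv), THF, rt, slow addition of 27 to 0.002 M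
Reagents that add atoms: none
Why: CrCl2 (divalent chromium) inserts into the C13–Br bond by two single-electron transfers to give allylchromium 28 (trivalent chromium), which adds through its γ-carbon C7 to the tethered C8 aldehyde in a six-membered chair (Nozaki–Hiyama–Kishi allylation; the closest known cases are chromium-mediated couplings of 2-(bromomethyl)acrylates and of 3-(bromomethyl)butenolides with aldehydes). The ten-membered carbocycle is closed by this C7→C8 bond in a 10-exo-trig mode, and the allyl shift turns C11–C13 into the exocyclic methylene. C7 should be set by attack on the butenolide face opposite to the C5 substituent on C6, which gives the trans-fused lactone; C8 should be set by the chair in which the aldehyde chain is equatorial and the ring-locked allyl unit (C6 trans to C13) places the C8–O bond anti to C7–C6, that is 8S. The step needs γ- over α-attack, which allylchromium reagents show, and ring closure over oligomerisation, which high dilution and the two cis alkenes that fold the chain should favour. Because the lactone oxygen already sits on C6 and the C2 and C14 oxygens are silylated, no other hydroxyl can compete for the lactone carbonyl.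

Step 21
Reactants: 29 macrocyclic C8 alcohol; 30 angelic acid
Product: 32 (3aR,4S,6E,8S,10Z,11aR)-8-[(tert-butyldimethylsilyl)oxy]-6-{[(tert-butyldimethylsilyl)oxy]methyl}-10-methyl-3-methylidene-2-oxo-2,3,3a,4,5,8,9,11a-octahydrocyclodeca[b]furan-4-yl (2Z)-2-methylbut-2-enoate, via mixed anhydride 31 (not isolated)
Conditions: 30, 2,4,6-trichlorobenzoyl chloride, Et3N, toluene, rt; then 29, 80 °C
Reagents that add atoms: none
Why: Yamaguchi-type acylation through the mixed anhydride, run without a nucleophilic catalyst, should acylate the C8 hydroxyl while keeping the Z geometry of the 2-methylbut-2-enoyl group.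

Step 22
Reactants: 32 bis-TBS angelate
Product: 33 (3aR,4S,6E,8S,10Z,11aR)-8-hydroxy-6-(hydroxymethyl)-10-methyl-3-methylidene-2-oxo-2,3,3a,4,5,8,9,11a-octahydrocyclodeca[b]furan-4-yl (2Z)-2-methylbut-2-enoate
Conditions: HF·pyridine, pyridine, THF, 0 °C → rt
Reagents that add atoms: none
Why: Buffered fluoride-mediated desilylation should cleave both Si–O bonds without harming the angelate or the α-methylene lactone.

**Compound list**

1 | but-2-yne-1,4-diol | OCC#CCO | starting material
2 | 4-[(tert-butyldimethylsilyl)oxy]but-2-yn-1-ol | OCC#CCO[Si](C)(C)C(C)(C)C | intermediate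
3 | sodium cyclic alkenylalanate from 2 (five-membered ring Al–O–C2–C1=C10, two 2-methoxyethoxy groups on Al) | [Na+].COCCO[Al-]1(OCCOC)OCC=C1CO[Si](C)(C)C(C)(C)C | intermediate
4 | (2Z)-4-[(tert-butyldimethylsilyl)oxy]-3-iodobut-2-en-1-ol | OC/C=C(\I)CO[Si](C)(C)C(C)(C)C | intermediate
5 | tert-butyl bromoacetate | BrCC(=O)OC(C)(C)C | starting material
6 | (2-tert-butoxy-2-oxoethyl)zinc bromide | Br[Zn]CC(=O)OC(C)(C)C | intermediate
7 | tert-butyl (3E)-3-{[(tert-butyldimethylsilyl)oxy]methyl}-5-hydroxypent-3-enoate | OC/C=C(\CC(=O)OC(C)(C)C)CO[Si](C)(C)C(C)(C)C | intermediate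
8 | tert-butyl (3E)-3-{[(tert-butyldimethylsilyl)oxy]methyl}-5-oxopent-3-enoate | O=C/C=C(\CC(=O)OC(C)(C)C)CO[Si](C)(C)C(C)(C)C | intermediate
9 | bis[(1R,2S,3R,5R)-isopinocampheyl]borinate of alcohol 10 (boron on the C2 oxygen) | C=C(C)C[C@H](OB([C@@H]1C[C@@H]2C[C@H]([C@H]1C)C2(C)C)[C@@H]1C[C@@H]2C[C@H]([C@H]1C)C2(C)C)/C=C(\CC(=O)OC(C)(C)C)CO[Si](C)(C)C(C)(C)C | intermediate
10 | tert-butyl (3E,5S)-3-{[(tert-butyldimethylsilyl)oxy]methyl}-5-hydroxy-7-methylocta-3,7-dienoate | C=C(C)C[C@H](O)/C=C(\CC(=O)OC(C)(C)C)CO[Si](C)(C)C(C)(C)C | intermediate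
11 | (3E,5S)-3-{[(tert-butyldimethylsilyl)oxy]methyl}-7-methylocta-3,7-diene-1,5-diol | C=C(C)C[C@H](O)/C=C(\CCO)CO[Si](C)(C)C(C)(C)C | intermediate
12 | (4S,5E)-6-{[(tert-butyldimethylsilyl)oxy]methyl}-2-methyl-8-[(triethylsilyl)oxy]octa-1,5-dien-4-ol | C=C(C)C[C@H](O)/C=C(\CCO[Si](CC)(CC)CC)CO[Si](C)(C)C(C)(C)C | intermediate
13 | (4S,5E)-6-{[(tert-butyldimethylsilyl)oxy]methyl}-2-methyl-8-[(triethylsilyl)oxy]octa-1,5-dien-4-yl prop-2-enoate | C=C(C)C[C@H](OC(=O)C=C)/C=C(\CCO[Si](CC)(CC)CC)CO[Si](C)(C)C(C)(C)C | intermediate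
14 | (6S)-6-[(1E)-2-{[(tert-butyldimethylsilyl)oxy]methyl}-4-[(triethylsilyl)oxy]but-1-en-1-yl]-4-methyl-5,6-dihydro-2H-pyran-2-one | CC1=CC(=O)O[C@@H](C1)/C=C(\CCO[Si](CC)(CC)CC)CO[Si](C)(C)C(C)(C)C | intermediate
15 | (2Z,5S,6E)-7-{[(tert-butyldimethylsilyl)oxy]methyl}-5-hydroxy-N-methoxy-N,3-dimethyl-9-[(triethylsilyl)oxy]nona-2,6-dienamide | CON(C)C(=O)/C=C(C)\C[C@H](O)/C=C(\CCO[Si](CC)(CC)CC)CO[Si](C)(C)C(C)(C)C | intermediate
16 | (2Z,5S,6E)-5-[(tert-butyldimethylsilyl)oxy]-7-{[(tert-butyldimethylsilyl)oxy]methyl}-N-methoxy-N,3-dimethyl-9-[(triethylsilyl)oxy]nona-2,6-dienamide | CON(C)C(=O)/C=C(C)\C[C@H](O[Si](C)(C)C(C)(C)C)/C=C(\CCO[Si](CC)(CC)CC)CO[Si](C)(C)C(C)(C)C | intermediate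
17 | 1-methoxy-4-[(prop-2-yn-1-yloxy)methyl]benzene (4-methoxybenzyl propargyl ether) | C#CCOCc1ccc(OC)cc1 | starting material
18 | lithium acetylide of 17 | [Li]C#CCOCc1ccc(OC)cc1 | intermediate
19 | (5Z,8S,9E)-8-[(tert-butyldimethylsilyl)oxy]-10-{[(tert-butyldimethylsilyl)oxy]methyl}-1-[(4-methoxybenzyl)oxy]-6-methyl-12-[(triethylsilyl)oxy]dodeca-5,9-dien-2-yn-4-one | COc1ccc(COCC#CC(=O)/C=C(C)\C[C@H](O[Si](C)(C)C(C)(C)C)/C=C(\CCO[Si](CC)(CC)CC)CO[Si](C)(C)C(C)(C)C)cc1 | intermediate
20 | (4R,5Z,8S,9E)-8-[(tert-butyldimethylsilyl)oxy]-10-{[(tert-butyldimethylsilyl)oxy]methyl}-1-[(4-methoxybenzyl)oxy]-6-methyl-12-[(triethylsilyl)oxy]dodeca-5,9-dien-2-yn-4-ol | COc1ccc(COCC#C[C@H](O)/C=C(C)\C[C@H](O[Si](C)(C)C(C)(C)C)/C=C(\CCO[Si](CC)(CC)CC)CO[Si](C)(C)C(C)(C)C)cc1 | intermediate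
21 | sodium cyclic alkenylalanate from 20 (five-membered ring Al–O–C6–C7=C11, two 2-methoxyethoxy groups on Al) | [Na+].COCCO[Al-]1(OCCOC)O[C@H](/C=C(C)\C[C@H](O[Si](C)(C)C(C)(C)C)/C=C(\CCO[Si](CC)(CC)CC)CO[Si](C)(C)C(C)(C)C)C=C1COCc1ccc(OC)cc1 | intermediate
22 | (2Z,4R,5Z,8S,9E)-8-[(tert-butyldimethylsilyl)oxy]-10-{[(tert-butyldimethylsilyl)oxy]methyl}-2-iodo-1-[(4-methoxybenzyl)oxy]-6-methyl-12-[(triethylsilyl)oxy]dodeca-2,5,9-trien-4-ol | COc1ccc(COC/C(I)=C/[C@H](O)/C=C(C)\C[C@H](O[Si](C)(C)C(C)(C)C)/C=C(\CCO[Si](CC)(CC)CC)CO[Si](C)(C)C(C)(C)C)cc1 | intermediate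
23 | (5R)-5-[(1Z,4S,5E)-4-[(tert-butyldimethylsilyl)oxy]-6-{[(tert-butyldimethylsilyl)oxy]methyl}-2-methyl-8-[(triethylsilyl)oxy]octa-1,5-dien-1-yl]-3-{[(4-methoxybenzyl)oxy]methyl}furan-2(5H)-one | O=C1O[C@@H](C=C1COCc1ccc(OC)cc1)/C=C(C)\C[C@H](O[Si](C)(C)C(C)(C)C)/C=C(\CCO[Si](CC)(CC)CC)CO[Si](C)(C)C(C)(C)C | intermediate
24 | (5R)-5-[(1Z,4S,5E)-4-[(tert-butyldimethylsilyl)oxy]-6-{[(tert-butyldimethylsilyl)oxy]methyl}-2-methyl-8-[(triethylsilyl)oxy]octa-1,5-dien-1-yl]-3-(hydroxymethyl)furan-2(5H)-one | O=C1O[C@@H](C=C1CO)/C=C(C)\C[C@H](O[Si](C)(C)C(C)(C)C)/C=C(\CCO[Si](CC)(CC)CC)CO[Si](C)(C)C(C)(C)C | intermediate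
25 | (5R)-3-(bromomethyl)-5-[(1Z,4S,5E)-4-[(tert-butyldimethylsilyl)oxy]-6-{[(tert-butyldimethylsilyl)oxy]methyl}-2-methyl-8-[(triethylsilyl)oxy]octa-1,5-dien-1-yl]furan-2(5H)-one | O=C1O[C@@H](C=C1CBr)/C=C(C)\C[C@H](O[Si](C)(C)C(C)(C)C)/C=C(\CCO[Si](CC)(CC)CC)CO[Si](C)(C)C(C)(C)C | intermediate
26 | (5R)-3-(bromomethyl)-5-[(1Z,4S,5E)-4-[(tert-butyldimethylsilyl)oxy]-6-{[(tert-butyldimethylsilyl)oxy]methyl}-8-hydroxy-2-methylocta-1,5-dien-1-yl]furan-2(5H)-one | O=C1O[C@@H](C=C1CBr)/C=C(C)\C[C@H](O[Si](C)(C)C(C)(C)C)/C=C(\CCO)CO[Si](C)(C)C(C)(C)C | intermediate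
27 | (5R)-3-(bromomethyl)-5-[(1Z,4S,5E)-4-[(tert-butyldimethylsilyl)oxy]-6-{[(tert-butyldimethylsilyl)oxy]methyl}-2-methyl-8-oxoocta-1,5-dien-1-yl]furan-2(5H)-one (key-step precursor) | O=C1O[C@@H](C=C1CBr)/C=C(C)\C[C@H](O[Si](C)(C)C(C)(C)C)/C=C(\CC=O)CO[Si](C)(C)C(C)(C)C | intermediate
28 | C13 allylchromium dichloride of 27 (trivalent chromium) | O=C1O[C@@H](C=C1C[Cr](Cl)Cl)/C=C(C)\C[C@H](O[Si](C)(C)C(C)(C)C)/C=C(\CC=O)CO[Si](C)(C)C(C)(C)C | intermediate
29 | (3aR,4S,6E,8S,10Z,11aR)-8-[(tert-butyldimethylsilyl)oxy]-6-{[(tert-butyldimethylsilyl)oxy]methyl}-4-hydroxy-10-methyl-3-methylidene-3a,4,5,8,9,11a-hexahydrocyclodeca[b]furan-2(3H)-one (key-step product) | C=C1C(=O)O[C@@H]2/C=C(/C)C[C@H](O[Si](C)(C)C(C)(C)C)/C=C(/CO[Si](C)(C)C(C)(C)C)C[C@H](O)[C@@H]12 | intermediate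
30 | angelic acid, (2Z)-2-methylbut-2-enoic acid | C/C=C(/C)C(=O)O | starting material
31 | (2Z)-2-methylbut-2-enoic 2,4,6-trichlorobenzoic anhydride | C/C=C(/C)C(=O)OC(=O)c1c(Cl)cc(Cl)cc1Cl | intermediate
32 | (3aR,4S,6E,8S,10Z,11aR)-8-[(tert-butyldimethylsilyl)oxy]-6-{[(tert-butyldimethylsilyl)oxy]methyl}-10-methyl-3-methylidene-2-oxo-2,3,3a,4,5,8,9,11a-octahydrocyclodeca[b]furan-4-yl (2Z)-2-methylbut-2-enoate | C=C1C(=O)O[C@@H]2/C=C(/C)C[C@H](O[Si](C)(C)C(C)(C)C)/C=C(/CO[Si](C)(C)C(C)(C)C)C[C@H](OC(=O)/C(C)=C\C)[C@@H]12 | intermediate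
33 | (3aR,4S,6E,8S,10Z,11aR)-8-hydroxy-6-(hydroxymethyl)-10-methyl-3-methylidene-2-oxo-2,3,3a,4,5,8,9,11a-octahydrocyclodeca[b]furan-4-yl (2Z)-2-methylbut-2-enoate (CNP0270898.1) | C=C1C(=O)O[C@@H]2/C=C(/C)C[C@H](O)/C=C(/CO)C[C@H](OC(=O)/C(C)=C\C)[C@@H]12 | target

**Step count and risks**

Total step count: 22. Longest linear sequence: 22 steps (1 to 33); compounds 5, 17 and 30 enter as bought.

Steps most likely to fail:

Step 20. The chain may reach the allylchromium with the aldehyde substituent axial or through the other aldehyde face, so that ring closure erodes or reverses the configuration at C8. In that case the cyclisation is still run from 27, and the ring-closed C8 epimer of the macrocyclic alcohol F1 is not oxidised or discarded. It is esterified with angelic acid 30 under Mitsunobu conditions (PPh3, diisopropyl azodicarboxylate, toluene, 0 °C → rt). This forms the C8–O ester bond with inversion and returns to the route at 32, so that the C8 configuration is set by substitution instead of by the allylation.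

Step 13. The oxazaborolidine may fail to tell the cis-alkenyl from the alkynyl substituent, or the cross-conjugated enynone may isomerise at C4=C5 before it is reduced. The fallback sets out from amide 16, which is reduced with (i-Bu)2AlH (THF, −78 °C) to the (Z)-enal F2. Alkyne 17 is then added enantioselectively as its zinc acetylide (Me2Zn, the ProPhenol ligand enantiomer that gives the (R)-carbinol, toluene, 0 °C). This gives 20 directly and bypasses the ynone.

Step 21. The activated angeloyl unit may isomerise to the (E)-2-methylbut-2-enoyl (tigloyl) group, or the hindered C8 hydroxyl may not be acylated at the temperature the alkene geometry tolerates. The fallback sets out from 29, which is esterified with 2-[bis(2,2,2-trifluoroethoxy)phosphoryl]propanoic acid (dicyclohexylcarbodiimide, 4-dimethylaminopyridine cat., CH2Cl2) to the phosphonate ester F3. Still–Gennari olefination with acetaldehyde (KN(SiMe3)2, 18-crown-6, THF, −78 °C) then builds the Z alkene of the angelate on the molecule and returns to the route at 32.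

**Further compounds**

F1 | step 20 | (3aR,4R,6E,8S,10Z,11aR)-8-[(tert-butyldimethylsilyl)oxy]-6-{[(tert-butyldimethylsilyl)oxy]methyl}-4-hydroxy-10-methyl-3-methylidene-3a,4,5,8,9,11a-hexahydrocyclodeca[b]furan-2(3H)-one (C8 epimer of 29) | C=C1C(=O)O[C@@H]2/C=C(/C)C[C@H](O[Si](C)(C)C(C)(C)C)/C=C(/CO[Si](C)(C)C(C)(C)C)C[C@@H](O)[C@@H]12
F2 | step 13 | (2Z,5S,6E)-5-[(tert-butyldimethylsilyl)oxy]-7-{[(tert-butyldimethylsilyl)oxy]methyl}-3-methyl-9-[(triethylsilyl)oxy]nona-2,6-dienal | O=C/C=C(C)\C[C@H](O[Si](C)(C)C(C)(C)C)/C=C(\CCO[Si](CC)(CC)CC)CO[Si](C)(C)C(C)(C)C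
F3 | step 21 | C8 2-[bis(2,2,2-trifluoroethoxy)phosphoryl]propanoate of 29 (both epimers at the phosphonate carbon) | C=C1C(=O)O[C@@H]2/C=C(/C)C[C@H](O[Si](C)(C)C(C)(C)C)/C=C(/CO[Si](C)(C)C(C)(C)C)C[C@H](OC(=O)C(C)P(=O)(OCC(F)(F)F)OCC(F)(F)F)[C@@H]12
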